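Atom numbering (germacrane) used throughout: ring C1H=C10(C14H3)–C9H2–C8H(O‑lactone)–C7H–C6H(O)–C5H=C4(C15H2O)–C3H(O)–C2H2; lactone C7–C11(=C13H2)–C12(=O)–O–C8. Compound numbers 1–34 are those of the steps and the list.

## Analysis of the target

Compound 34 is a germacranolide: a ten-membered carbocycle with two E trisubstituted double bonds, C1=C10 and C4=C5, and an α-methylene-γ-butyrolactone trans-fused across C7–C8. Of its four ring stereocentres, C6 (R), C7 (R) and C8 (S) are contiguous, with H7 and H8 trans and the C6 and C8 oxygens syn along the C5–C9 backbone. C3 (R) stands alone on the far side of the C4=C5 bond, and the two (R)-2-methylbutanoyl groups on O6 and O15 bring two more centres from the acid. The exocyclic enoate is a Michael acceptor, and the 1,5-diene of the medium ring can undergo Cope rearrangement on heating or transannular cyclisation in strong acid. All three ring C–O bonds are allylic or next to the lactone, an acyl group can move from O15 to a free O3, and the lactone can move from O8 to a free O6, since both are γ to C12. The synthesis is hard because a ten-membered ring has to be closed with both E alkenes intact, and because three hydroxyls must be told apart (two acylated, one free). The plan rests on C2: it is the only ring methylene lying between an sp2 carbon (C1) and a carbinol (C3). The C1–C2 bond is therefore an sp2–sp3 bond whose formation creates no stereocentre, and it can be made last from a C1 alkenyl bromide and a C2 primary iodide under reductive nickel catalysis, with C2 reacting as a radical that keeps its β-silyloxy group.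

## Retrosynthetic reasoning

Endgame. 34 comes from 33 by removal of the C3 silyl group, which is kept to the end so that O3 is never free during acylation. 33 comes from diol 31 and two equivalents of acid 32, the two identical esters being made in one operation. 31 comes from 30, in which O6 and O15, cis to each other on the C4=C5 bond, are tied up in one seven-membered acetonide. 30 comes from 27 through Mannich base 28. The methylene is put in after ring closure, because an exocyclic enoate would be a radical acceptor in the ring-closing step, and before the esters, because the enolate chemistry would endanger their α-centres.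

Ring closure. 27 is cut at C1–C2 to give 26. Every other ring bond is worse: it is part of a stereodefined alkene, or flanked by the C6–C7–C8 triad, or (C2–C3, C3–C4) would have to create C3 during closure. Cutting C1–C2 leaves all four stereocentres, both E alkenes, the lactone and C14 in the open chain. The forward step only has to join an alkenyl bromide and a primary iodide within one molecule with retention at C1. It must pass through a C2 radical and not a C2–metal species, so the reductant is chosen not to insert into the C–I bond.

Functional-group changes before closure. 26 comes from alcohol 25 by iodination, 25 from 24 by selective loss of the primary silyl group, and 24 from diol 23 by ketalisation. The C2/C3 oxygens are differentiated by the size of their silyl groups and the C6/C15 pair by the ketal.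

Fragment union. 23 is cut at C5–C6 into aldehyde 13 and alkenyl iodide 20. This divides the molecule into two pieces of similar size at a carbinol. The E iodoalkene of 20 reacts with retention, so C15 ends up cis to C6 as the E ring alkene requires. C6 is set by Felkin–Anh addition to the α-branched aldehyde.

Lactone fragment. 13 comes from vinyl lactone 11 by oxidative cleavage, and 11 from butenolide 10 by conjugate addition of a vinyl group. This addition makes C6–C7 and sets C7 trans to the existing C8 substituent. 10 comes from acrylate 9 by ring-closing metathesis, and 9 from dienol 8.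

Bromoalkene and C8. 8 comes from enynol 6 by methylalumination and bromination, which fixes C14 and the E bromoalkene in one step. 6 comes from 5 and chlorohydrin 3, and 3 from 1 and 2. C8 is thus taken from the chiral pool, the alkyne opening the epoxide at C9 and a one-carbon homologation providing the vinyl group at C7.

C2–C5 fragment. 20 comes from ester 19 by reduction and 19 from 18 by silylation. 18 is cut at C3–C4 into 14 and 15 by an iodo-aldol reaction that makes the Z iodoalkene, the C15 ester carbon and the C3 carbinol in a single step.

## Alternatives that were turned down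

Alternative 1: ring expansion by anionic oxy-Cope rearrangement. The disconnection cuts C2–C3 and joins C5 to C10, so that the ten-membered ring is traced back to the six-membered precursor of A1 (ring C5–C10, with the C1=C2 vinyl group on a C10 carbinol and the C3=C4 alkenyl group on C5, trans to it). In the forward step a potassium alkoxide, activated by a crown ether, undergoes the [3,3] shift that makes C2–C3 and breaks C5–C10. The resulting C10 enolate is trapped in the same flask by an N-aryl triflimide as enol triflate A1. In its favour, no end-to-end closure and no dilution are needed, the reaction type is thoroughly established for (E)-cyclodecenones, the chair transition state gives the E C4=C5 bond, and C6, C7 and C8 can be set beforehand on a six-membered ring. On precedent and reliability of ring formation it is stronger than the chosen route. Against it for 34, C3 becomes a stereocentre in the sigmatropic step itself, so its configuration depends on the geometry of a C3 enol ether and on a chair-versus-boat preference that the neighbouring substituents can upset. A1 still lacks the C14 methyl (a cross-coupling at the triflate) and the lactone (C12 is at the alcohol level and must be unmasked, oxidised and closed on O8). It also carries three kinds of protecting groups, of which the C3 acetal needs acid in the presence of the sensitive diene. Its densely substituted six-membered precursor is itself long to make. The chosen route gives up precedent for the ring-forming step but brings C14, the lactone and all four stereocentres into the closure, so that only five steps follow it.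

Alternative 2: ring contraction by [2,3]-Wittig rearrangement. The disconnection cuts C6–C7 and joins C13 to O6, so that the carbocycle is traced back to the thirteen-membered cyclic ether that is the precursor of A2. In the forward step an alkyllithium removes a propargylic proton at C6, the carbanion attacks C7 through a five-membered transition state, the C13–O bond breaks, and the ring contracts to cyclodecenynol A2 with the C6 hydroxyl, the C7 centre and the C11=C13 methylene. In its favour, a macrocyclic ether is easier to close than a carbocycle, the contraction is a known way to ten-membered germacrane rings, and C6, C7 and the exocyclic methylene arise together. On these points it is stronger. Against it, A2 has a triple bond at C4–C5 and no C15. Converting a strained ring alkyne into the E C4=C5 bond with a hydroxymethyl group on C4 needs a regio- and stereoselective hydrometalation followed by a one-carbon coupling. C12 must then be oxidised and closed on O8 while O6, equally γ to C12, is free. The facial course of the shift depends on the remote C3 and C8 centres. The chosen route fixes C15, the alkene geometry and the lactone in 13 and 20 before the ring is closed.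

Alternative 3: nickel-catalysed reductive alkyne–aldehyde macrocyclisation. The disconnection is C3–C4, and the open-chain precursor of A3 carries a C3 aldehyde and a C4≡C5 alkyne between C15 and C6. In the forward step zerovalent nickel with a bulky N-heterocyclic carbene joins aldehyde and alkyne in an oxanickelacycle, and a trialkylsilane cleaves it to give A3 with the ring, the E C4=C5 bond and the C3 silyl ether. In its favour, ring, alkene geometry and C3–O bond are made at once, the lactone and C6–C8 are already in place, and reductive ynal macrocyclisation is a known ring closure. On step economy and on precedent for the closure it is at least as strong as the chosen route. Against it, C3 is created during closure under a remote or ligand-derived bias that cannot be predicted. The internal alkyne has similar groups on both carbons, so the exocyclic mode (bond to C5, nine-membered ring) competes. The C3 aldehyde is β,γ-unsaturated through C1=C10 and prone to conjugation, and ten-membered rings are at the strained end for this reaction. The chosen route sets C3 in step 9 and leaves the closure of 26 to 27 free of any regio- or stereochemical question, at the price of an untested intramolecular variant.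

Key step: step 16

Assumption: the (S)-configured oxazaborolidinium catalyst of step 9 is taken to direct attack to the face of 15 that gives the (1S) carbinol of 18; if a test shows the opposite sense, the (R)-catalyst is used and nothing else changes.

## Route

Step 1
Reactants: 1 (S)-epichlorohydrin; 2 ethynyltrimethylsilane
Product: 3 (2S)-1-chloro-5-(trimethylsilyl)pent-4-yn-2-ol
Conditions: 2, n-BuLi, THF, −78 °C; BF3·OEt2; then 1, −78 °C
Reagents that add atoms: none
Why: Yamaguchi–Hirao opening: the BF3-activated lithium acetylide attacks the unsubstituted epoxide carbon (C9) faster than it displaces chloride, and the C8 centre is not touched.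

Step 2
Reactants: 3 (2S)-1-chloro-5-(trimethylsilyl)pent-4-yn-2-ol
Product: 5 (3S)-6-(trimethylsilyl)hex-1-en-5-yn-3-ol, via alkynyl epoxide 4 (not isolated)
Conditions: Me3S I, n-BuLi (excess), THF, −20 → 25 °C
Reagents that add atoms: trimethylsulfonium iodide, C[S+](C)C.[I-]
Why: The sulfonium ylide first closes the chlorohydrin to epoxide 4 and then opens it at the CH2 terminus (C7); a further equivalent eliminates the β-alkoxysulfonium salt to the allylic alcohol (one-carbon homologation of an epoxide). Only C7 reacts, so C8 keeps its configuration.

Step 3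
Reactants: 5 (3S)-6-(trimethylsilyl)hex-1-en-5-yn-3-ol
Product: 6 (3S)-hex-1-en-5-yn-3-ol
Conditions: K2CO3 (cat.), MeOH, 25 °C
Reagents that add atoms: none
Why: Base-catalysed methanolysis of the alkynyl C–Si bond; nothing else in 5 is base-labile.

Step 4
Reactants: 6 (3S)-hex-1-en-5-yn-3-ol
Product: 8 (3S,5E)-6-bromo-5-methylhexa-1,5-dien-3-ol, via alkenylalane 7 (not isolated)
Conditions: Me3Al (3 equiv), Cp2ZrCl2 (25 mol %), CH2Cl2, 0 → 25 °C; then N-bromosuccinimide, THF, −30 → 0 °C
Reagents that add atoms: trimethylaluminium, C[Al](C)C; N-bromosuccinimide, O=C1CCC(=O)N1Br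
Why: Negishi zirconium-catalysed methylalumination adds CH3 and Al syn across the terminal alkyne with the methyl on the internal carbon (C10); the hydroxyl is carried as its aluminium alkoxide and the monosubstituted alkene reacts far more slowly. Bromination of the C–Al bond with retention gives the (E)-bromoalkene.

Step 5
Reactants: 8 (3S,5E)-6-bromo-5-methylhexa-1,5-dien-3-ol
Product: 9 (3S,5E)-6-bromo-5-methylhexa-1,5-dien-3-yl prop-2-enoate
Conditions: acryloyl chloride, Et3N, CH2Cl2, 0 °C
Reagents that add atoms: acryloyl chloride, C=CC(=O)Cl
Why: Acylation of a secondary allylic alcohol by an acid chloride; no stereocentre takes part.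

Step 6
Reactants: 9 (3S,5E)-6-bromo-5-methylhexa-1,5-dien-3-yl prop-2-enoate
Product: 10 (5S)-5-[(2E)-3-bromo-2-methylprop-2-en-1-yl]furan-2(5H)-one
Conditions: second-generation Grubbs catalyst RuCl2(=CHPh)(PCy3)(H2IMes) (5 mol %), CH2Cl2, 40 °C
Reagents that add atoms: none
Why: Ring-closing metathesis between the acrylate and the terminal vinyl group gives the five-membered unsaturated lactone; the trisubstituted bromoalkene does not enter metathesis.

Step 7
Reactants: 10 (5S)-5-[(2E)-3-bromo-2-methylprop-2-en-1-yl]furan-2(5H)-one
Product: 11 (4S,5S)-5-[(2E)-3-bromo-2-methylprop-2-en-1-yl]-4-ethenyloxolan-2-one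
Conditions: CH2=CHMgBr (3 equiv), CuBr·SMe2 (1.5 equiv), THF, −78 → −40 °C; NH4Cl
Reagents that add atoms: vinylmagnesium bromide, C=C[Mg]Br
Why: Conjugate addition of a vinyl cuprate to a 5-substituted butenolide; the reagent reaches C7 from the face anti to the C8 side chain, which gives the trans lactone and sets C7.

Step 8
Reactants: 11 (4S,5S)-5-[(2E)-3-bromo-2-methylprop-2-en-1-yl]-4-ethenyloxolan-2-one
Product: 13 (2S,3R)-2-[(2E)-3-bromo-2-methylprop-2-en-1-yl]-5-oxooxolane-3-carbaldehyde, via vicinal diol 12 (not isolated)
Conditions: OsO4 (2 mol %), N-methylmorpholine N-oxide, acetone–H2O, 0 °C; then NaIO4, 25 °C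
Reagents that add atoms: N-methylmorpholine N-oxide, C[N+]1([O-])CCOCC1; water, O
Why: Catalytic osmylation should pick the monosubstituted vinyl group over the electron-poor, hindered bromoalkene, and periodate cleaves diol 12 to the aldehyde (Lemieux–Johnson sequence). The near-neutral medium spares the enolisable C7 centre.

Step 9
Reactants: 14 methyl propiolate; 15 (tert-butyldimethylsilyloxy)acetaldehyde
Product: 18 methyl (2Z)-2-[(1S)-2-{[tert-butyl(dimethyl)silyl]oxy}-1-hydroxyethyl]-3-iodoprop-2-enoate, via silyl allenolate 16 (not isolated), via trimethylsilyl ether 17 (not isolated)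
Conditions: TMSI (1.2 equiv), (S)-oxazaborolidinium triflimide [from (S)-3,3-diphenyl-1-(2-methylphenyl)tetrahydro-1H,3H-pyrrolo[1,2-c][1,3,2]oxazaborole and HNTf2] (20 mol %), CH2Cl2, −78 °C; then aqueous citric acid, THF, 0 °C
Reagents that add atoms: iodotrimethylsilane, C[Si](C)(C)I
Why: Catalytic asymmetric three-component iodo-aldol (β-iodo Morita–Baylis–Hillman) reaction: TMSI adds to 14 to give allenolate 16, whose α-carbon (C4) attacks the catalyst-bound aldehyde and gives the Z iodoalkene (I cis to CO2Me) under kinetic control. The chiral boron cation shields one face of 15 and so sets C3.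

Step 10
Reactants: 18 methyl (2Z)-2-[(1S)-2-{[tert-butyl(dimethyl)silyl]oxy}-1-hydroxyethyl]-3-iodoprop-2-enoate
Product: 19 methyl (2Z)-2-[(1S)-2-{[tert-butyl(dimethyl)silyl]oxy}-1-{[tri(propan-2-yl)silyl]oxy}ethyl]-3-iodoprop-2-enoate
Conditions: TIPSOTf, 2,6-lutidine, CH2Cl2, −78 → 0 °C
Reagents that add atoms: triisopropylsilyl trifluoromethanesulfonate, CC(C)[Si](OS(=O)(=O)C(F)(F)F)(C(C)C)C(C)C
Why: Silylation of a hindered secondary alcohol with a silyl triflate and a non-nucleophilic base; the bulky group is chosen because it outlasts the primary silyl ether in step 14.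

Step 11
Reactants: 19 methyl (2Z)-2-[(1S)-2-{[tert-butyl(dimethyl)silyl]oxy}-1-{[tri(propan-2-yl)silyl]oxy}ethyl]-3-iodoprop-2-enoate
Product: 20 (2E,3S)-4-{[tert-butyl(dimethyl)silyl]oxy}-2-(iodomethylidene)-3-{[tri(propan-2-yl)silyl]oxy}butan-1-ol
Conditions: i-Bu2AlH (2.5 equiv), CH2Cl2, −78 °C
Reagents that add atoms: none
Why: Low-temperature 1,2-reduction of the conjugated ester to the C15 allylic alcohol; the alkenyl iodide and both silyl ethers are inert, and the alkene geometry is unchanged (the descriptor changes only by the priority rules).

Step 12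
Reactants: 20 (2E,3S)-4-{[tert-butyl(dimethyl)silyl]oxy}-2-(iodomethylidene)-3-{[tri(propan-2-yl)silyl]oxy}butan-1-ol; 13 (2S,3R)-2-[(2E)-3-bromo-2-methylprop-2-en-1-yl]-5-oxooxolane-3-carbaldehyde
Product: 23 seco diol with free C6 and C15 hydroxyls, via dilithio species 21 (not isolated), via alkenylmagnesium species 22 (not isolated)
Conditions: 20 (1.3 equiv), MeLi (1 equiv per 20), then t-BuLi (2 equiv per 20), Et2O, −78 °C; MgBr2·OEt2; then 13, THF, −78 °C; NH4Cl
Reagents that add atoms: none
Why: Iodine–lithium exchange with retention and transmetalation give an alkenylmagnesium reagent that adds to the aldehyde but not to the lactone at −78 °C, so that C15 stays cis to C6. Felkin–Anh addition anti to the C7–C8 bond (the larger, oxygen-bearing branch) and past H7 should favour the 6R alcohol, with O6 on the side of C11 as in 34. Any 6S epimer is removed at 24.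

Step 13
Reactants: 23 seco diol with free C6 and C15 hydroxyls
Product: 24 seco acetonide with C2 tert-butyldimethylsilyl ether
Conditions: 2,2-dimethoxypropane, PPTS (cat.), CH2Cl2, 25 °C
Reagents that add atoms: 2,2-dimethoxypropane, COC(C)(C)OC
Why: Acid-catalysed transketalisation; O6 and O15 are cis on the C4=C5 bond and close a 4,7-dihydro-1,3-dioxepine, and no other diol is present.

Step 14
Reactants: 24 seco acetonide with C2 tert-butyldimethylsilyl ether
Product: 25 seco acetonide with free C2 hydroxyl
Conditions: HF·pyridine, pyridine, THF, 0 °C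
Reagents that add atoms: none
Why: Buffered HF·pyridine cleaves a primary tert-butyldimethylsilyl ether far faster than a secondary triisopropylsilyl ether, and the buffered medium leaves the ketal and the lactone.

Step 15
Reactants: 25 seco acetonide with free C2 hydroxyl
Product: 26 seco C1 (E)-alkenyl bromide and C2 primary iodide
Conditions: I2, PPh3, imidazole, CH2Cl2, 0 → 25 °C, dark
Reagents that add atoms: iodine, II
Why: Appel-type iodination (Garegg–Samuelsson conditions) of the primary alcohol by SN2 displacement of the alkoxyphosphonium ion; imidazole keeps the medium non-acidic for the ketal.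

Step 16
Reactants: 26 seco C1 (E)-alkenyl bromide and C2 primary iodide
Product: 27 ten-membered (E,E)-diene lactone with C6/C15 acetonide and C3 triisopropylsilyl ether
Conditions: NiBr2(dme) (30 mol %), 4,4'-di-tert-butyl-2,2'-bipyridine (36 mol %), Mn powder (5 equiv), DMA, 25 °C; 26 added by syringe pump over 12 h to a final 0.002 M
Reagents that add atoms: none
Why: Proposed new method: oxidative addition of the C1–Br bond to zerovalent nickel (made from NiBr2(dme), the bipyridine and Mn) gives an alkenylnickel bromide with retention; iodine-atom transfer from C2 to a monovalent nickel species then releases a primary radical, which the alkenylnickel centre of the same molecule traps, and the trivalent nickel species so formed makes C1–C2 by reductive elimination. The closest known reaction type is the intermolecular nickel-catalysed reductive cross-electrophile coupling of alkenyl bromides with primary alkyl iodides; its use for closing a ring of this size is untested. The ten-membered ring is closed end to end: radical capture gives an eleven-membered nickelacycle, which contracts to the carbocycle on reductive elimination. No stereocentre is formed, since C3, C6, C7, C8, both E alkenes and the trans lactone are already present. The step needs chemoselective activation (sp2 C–Br by zerovalent nickel, sp3 C–I by atom transfer), which the two different halides provide, retention of the E geometry at C1, which alkenylnickel species normally show at 25 °C, and capture within the molecule rather than between molecules, which slow addition into a solution of high nickel loading favours. Because C2 reacts as a free radical the neighbouring C3–O bond stays, whereas a C2–metal bond would expel the silanolate; for the same reason Mn is the reductant and not Zn, which can insert directly into primary C–I bonds in amide solvents.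

Step 17
Reactants: 27 ten-membered (E,E)-diene lactone with C6/C15 acetonide and C3 triisopropylsilyl ether
Product: 28 C11 dimethylaminomethyl lactone (Mannich base)
Conditions: LiN(iPr)2, THF, −78 °C; then CH2=NMe2 I (Eschenmoser's salt), −78 → 0 °C
Reagents that add atoms: N,N-dimethylmethyleneiminium iodide, C=[N+](C)C.[I-]
Why: The kinetic lithium enolate of the lactone (C11 is the only acidic position) is aminomethylated by the iminium salt (Mannich reaction); the configuration at C11 is of no consequence.

Step 18
Reactants: 28 C11 dimethylaminomethyl lactone (Mannich base)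
Product: 30 α-methylene lactone with C6/C15 acetonide, via quaternary ammonium iodide 29 (not isolated)
Conditions: MeI, THF, 25 °C; then aqueous NaHCO3, EtOAc, 25 °C
Reagents that add atoms: none
Why: N-Methylation turns the amine into a leaving group and mild base eliminates it by E1cB to the exocyclic enoate; everything is kept at room temperature to avoid Cope rearrangement of the 1,5-diene.

Step 19
Reactants: 30 α-methylene lactone with C6/C15 acetonide
Product: 31 C6,C15-diol with C3 triisopropylsilyl ether
Conditions: AcOH–THF–H2O (3:1:1), 25 °C
Reagents that add atoms: none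
Why: The seven-membered allylic ketal hydrolyses in dilute acetic acid far faster than a secondary triisopropylsilyl ether, and the acid is too weak to start transannular cyclisation of the diene.

Step 20
Reactants: 31 C6,C15-diol with C3 triisopropylsilyl ether; 32 (R)-2-methylbutanoic acid
Product: 33 C6,C15-bis[(R)-2-methylbutanoate] with C3 triisopropylsilyl ether
Conditions: 32 (3 equiv), DCC, DMAP (cat.), CH2Cl2, 0 → 25 °C
Reagents that add atoms: none
Why: Steglich esterification of the primary C15 and the secondary allylic C6 hydroxyl with the same acid; carbodiimide activation at or below 25 °C should leave the α-centre of 32 intact. O3 is still silylated, so only two esters form.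

Step 21
Reactants: 33 C6,C15-bis[(R)-2-methylbutanoate] with C3 triisopropylsilyl ether
Product: 34 CNP0164325.1
Conditions: HF·pyridine, pyridine, THF, 0 → 25 °C
Reagents that add atoms: none
Why: Fluoride-assisted Si–O cleavage under buffered, non-basic conditions frees O3 without triggering acyl migration from O15 or addition to the methylene lactone.

## Compound list

1 | (S)-epichlorohydrin, (2S)-2-(chloromethyl)oxirane | ClC[C@@H]1CO1 | starting material
2 | ethynyltrimethylsilane | C#C[Si](C)(C)C | starting material
3 | (2S)-1-chloro-5-(trimethylsilyl)pent-4-yn-2-ol | ClC[C@@H](O)CC#C[Si](C)(C)C | intermediate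
4 | (2S)-2-[3-(trimethylsilyl)prop-2-yn-1-yl]oxirane (not isolated) | C[Si](C)(C)C#CC[C@H]1CO1 | intermediate
5 | (3S)-6-(trimethylsilyl)hex-1-en-5-yn-3-ol | C=C[C@@H](O)CC#C[Si](C)(C)C | intermediate
6 | (3S)-hex-1-en-5-yn-3-ol | C=C[C@@H](O)CC#C | intermediate
7 | dimethylaluminium alkoxide of (3S,5E)-6-(dimethylalumanyl)-5-methylhexa-1,5-dien-3-ol (not isolated) | C=C[C@@H](O[Al](C)C)C/C(C)=C/[Al](C)C | intermediate
8 | (3S,5E)-6-bromo-5-methylhexa-1,5-dien-3-ol | C=C[C@@H](O)C/C(C)=C/Br | intermediate
9 | (3S,5E)-6-bromo-5-methylhexa-1,5-dien-3-yl prop-2-enoate | C=CC(=O)O[C@H](C=C)C/C(C)=C/Br | intermediate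
10 | (5S)-5-[(2E)-3-bromo-2-methylprop-2-en-1-yl]furan-2(5H)-one | O=C1C=C[C@H](C/C(C)=C/Br)O1 | intermediate
11 | (4S,5S)-5-[(2E)-3-bromo-2-methylprop-2-en-1-yl]-4-ethenyloxolan-2-one (trans) | O=C1C[C@@H](C=C)[C@H](C/C(C)=C/Br)O1 | intermediate
12 | (4S,5S)-5-[(2E)-3-bromo-2-methylprop-2-en-1-yl]-4-(1,2-dihydroxyethyl)oxolan-2-one, both carbinol epimers (not isolated) | O=C1C[C@@H](C(O)CO)[C@H](C/C(C)=C/Br)O1 | intermediate
13 | (2S,3R)-2-[(2E)-3-bromo-2-methylprop-2-en-1-yl]-5-oxooxolane-3-carbaldehyde | O=C[C@@H]1CC(=O)O[C@H]1C/C(C)=C/Br | intermediate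
14 | methyl propiolate (methyl prop-2-ynoate) | C#CC(=O)OC | starting material
15 | (tert-butyldimethylsilyloxy)acetaldehyde | CC(C)(C)[Si](C)(C)OCC=O | starting material
16 | 3-iodo-1-methoxy-1-(trimethylsilyloxy)propa-1,2-diene (not isolated) | COC(O[Si](C)(C)C)=C=CI | intermediate
17 | methyl (2Z)-2-[(1S)-2-{[tert-butyl(dimethyl)silyl]oxy}-1-(trimethylsilyloxy)ethyl]-3-iodoprop-2-enoate (not isolated) | COC(=O)/C(=C\I)[C@H](O[Si](C)(C)C)CO[Si](C)(C)C(C)(C)C | intermediate
18 | methyl (2Z)-2-[(1S)-2-{[tert-butyl(dimethyl)silyl]oxy}-1-hydroxyethyl]-3-iodoprop-2-enoate | COC(=O)/C(=C\I)[C@H](O)CO[Si](C)(C)C(C)(C)C | intermediate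
19 | methyl (2Z)-2-[(1S)-2-{[tert-butyl(dimethyl)silyl]oxy}-1-{[tri(propan-2-yl)silyl]oxy}ethyl]-3-iodoprop-2-enoate | COC(=O)/C(=C\I)[C@H](O[Si](C(C)C)(C(C)C)C(C)C)CO[Si](C)(C)C(C)(C)C | intermediate
20 | (2E,3S)-4-{[tert-butyl(dimethyl)silyl]oxy}-2-(iodomethylidene)-3-{[tri(propan-2-yl)silyl]oxy}butan-1-ol | OC/C(=C\I)[C@H](O[Si](C(C)C)(C(C)C)C(C)C)CO[Si](C)(C)C(C)(C)C | intermediate
21 | lithium alkoxide of 20 with lithium in place of iodine (not isolated) | [Li]OC/C(=C\[Li])[C@H](O[Si](C(C)C)(C(C)C)C(C)C)CO[Si](C)(C)C(C)(C)C | intermediate
22 | bromomagnesium alkoxide of 20 with MgBr in place of iodine (not isolated) | Br[Mg]OC/C(=C\[Mg]Br)[C@H](O[Si](C(C)C)(C(C)C)C(C)C)CO[Si](C)(C)C(C)(C)C | intermediate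
23 | (4S,5S)-5-[(2E)-3-bromo-2-methylprop-2-en-1-yl]-4-[(1R,2E,4S)-5-{[tert-butyl(dimethyl)silyl]oxy}-1-hydroxy-3-(hydroxymethyl)-4-{[tri(propan-2-yl)silyl]oxy}pent-2-en-1-yl]oxolan-2-one | CC(C)(C)[Si](C)(C)OC[C@@H](O[Si](C(C)C)(C(C)C)C(C)C)/C(CO)=C/[C@@H](O)[C@@H]1CC(=O)O[C@H]1C/C(C)=C/Br | intermediate
24 | (4R,5S)-5-[(2E)-3-bromo-2-methylprop-2-en-1-yl]-4-{(4R)-6-[(1S)-2-{[tert-butyl(dimethyl)silyl]oxy}-1-{[tri(propan-2-yl)silyl]oxy}ethyl]-2,2-dimethyl-4,7-dihydro-1,3-dioxepin-4-yl}oxolan-2-one | CC(C)(C)[Si](C)(C)OC[C@@H](O[Si](C(C)C)(C(C)C)C(C)C)/C1=C/[C@@H](OC(C)(C)OC1)[C@@H]1CC(=O)O[C@H]1C/C(C)=C/Br | intermediate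
25 | (4R,5S)-5-[(2E)-3-bromo-2-methylprop-2-en-1-yl]-4-{(4R)-6-[(1S)-2-hydroxy-1-{[tri(propan-2-yl)silyl]oxy}ethyl]-2,2-dimethyl-4,7-dihydro-1,3-dioxepin-4-yl}oxolan-2-one | OC[C@@H](O[Si](C(C)C)(C(C)C)C(C)C)/C1=C/[C@@H](OC(C)(C)OC1)[C@@H]1CC(=O)O[C@H]1C/C(C)=C/Br | intermediate
26 | (4R,5S)-5-[(2E)-3-bromo-2-methylprop-2-en-1-yl]-4-{(4R)-6-[(1S)-2-iodo-1-{[tri(propan-2-yl)silyl]oxy}ethyl]-2,2-dimethyl-4,7-dihydro-1,3-dioxepin-4-yl}oxolan-2-one | IC[C@@H](O[Si](C(C)C)(C(C)C)C(C)C)/C1=C/[C@@H](OC(C)(C)OC1)[C@@H]1CC(=O)O[C@H]1C/C(C)=C/Br | intermediate
27 | (3R,6R,7R,8S,1(10)E,4E)-6,15-(isopropylidenedioxy)-3-{[tri(propan-2-yl)silyl]oxy}germacra-1(10),4-dien-12,8-olide | C1C(=O)O[C@H]2C/C(C)=C/C[C@@H](O[Si](C(C)C)(C(C)C)C(C)C)/C(COC(C)(C)O3)=C/[C@@H]3[C@H]12 | intermediate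
28 | (3R,6R,7R,8S)-13-(dimethylamino)-6,15-(isopropylidenedioxy)-3-{[tri(propan-2-yl)silyl]oxy}germacra-1(10),4-dien-12,8-olide, C11 epimers | CN(C)CC1C(=O)O[C@H]2C/C(C)=C/C[C@@H](O[Si](C(C)C)(C(C)C)C(C)C)/C(COC(C)(C)O3)=C/[C@@H]3[C@H]12 | intermediate
29 | N-methyl quaternary ammonium iodide of 28 (not isolated) | C[N+](C)(C)CC1C(=O)O[C@H]2C/C(C)=C/C[C@@H](O[Si](C(C)C)(C(C)C)C(C)C)/C(COC(C)(C)O3)=C/[C@@H]3[C@H]12.[I-] | intermediate
30 | (3R,6R,7R,8S)-6,15-(isopropylidenedioxy)-3-{[tri(propan-2-yl)silyl]oxy}germacra-1(10),4,11(13)-trien-12,8-olide | C=C1C(=O)O[C@H]2C/C(C)=C/C[C@@H](O[Si](C(C)C)(C(C)C)C(C)C)/C(COC(C)(C)O3)=C/[C@@H]3[C@H]12 | intermediate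
31 | (3R,6R,7S,8S)-6,15-dihydroxy-3-{[tri(propan-2-yl)silyl]oxy}germacra-1(10),4,11(13)-trien-12,8-olide (same spatial arrangement at C7; descriptor changes with priorities) | C=C1C(=O)O[C@H]2C/C(C)=C/C[C@@H](O[Si](C(C)C)(C(C)C)C(C)C)/C(CO)=C/[C@@H](O)[C@H]12 | intermediate
32 | (R)-2-methylbutanoic acid | CC[C@@H](C)C(=O)O | starting material
33 | (3R,6R,7R,8S)-6,15-bis{[(2R)-2-methylbutanoyl]oxy}-3-{[tri(propan-2-yl)silyl]oxy}germacra-1(10),4,11(13)-trien-12,8-olide | C=C1C(=O)O[C@H]2C/C(C)=C/C[C@@H](O[Si](C(C)C)(C(C)C)C(C)C)/C(COC(=O)[C@H](C)CC)=C/[C@@H](OC(=O)[C@H](C)CC)[C@H]12 | intermediate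
34 | CNP0164325.1, (3R,6R,7R,8S,1(10)E,4E)-3-hydroxy-6,15-bis{[(2R)-2-methylbutanoyl]oxy}germacra-1(10),4,11(13)-trien-12,8-olide | C=C1C(=O)O[C@H]2C/C(C)=C/C[C@@H](O)/C(COC(=O)[C@H](C)CC)=C/[C@@H](OC(=O)[C@H](C)CC)[C@H]12 | target

## Step count and least certain steps

Total: 21 steps. Longest linear sequence: 18 steps from 1 (steps 1–8 and 12–21); the C2–C5 fragment 20 takes 3 steps (9–11).

Step 16 (key step). The most likely failure is capture of the C2 radical by an alkenylnickel centre of another molecule, which gives dimers and oligomers, because a ten-membered ring has a low effective molarity. Next come reduction of the C2–I bond to a methyl group by hydrogen abstraction from the solvent, and partial loss of E geometry at C1 on nickel. The fallback sets out from 26 and comes back at 27. Copper-catalysed borylation of the primary iodide (CuI, PPh3, LiOMe, B2pin2, DMF, 25 °C) gives the C2 pinacol boronate F1, which is stable towards loss of the β-silyloxy group. An intramolecular B-alkyl Suzuki–Miyaura coupling with the C1 alkenyl bromide (Pd(OAc)2, RuPhos, K3PO4, toluene–water, high dilution, not above 60 °C because of the 1,5-diene) then closes the same C1–C2 bond. Both are known reaction types.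

Step 9. Enantioselectivity may be eroded, because TMSI alone promotes an uncatalysed background reaction and the α-silyloxy group of 15 can offer the boron cation a second binding mode. The fallback sets out from 14 and 15 and returns at 18. MgI2 in CH2Cl2 at 0 °C gives the racemic (Z)-iodo-aldol ester F2. Acetylation (Ac2O, pyridine) gives the racemic acetate F3. A lipase (Burkholderia cepacia lipase, phosphate buffer of pH 7, 30 °C) should hydrolyse the (S)-acetate to 18 and leave the (R)-acetate F4, which is separated.

Step 12. Facial selectivity at C6 may be poor, since 1,2-induction from a ring carbon without an α-heteroatom is often weak. The basic reagent may also enolise 13, with epimerisation at C7 or β-elimination of the C8 carboxylate, and the new C6 alkoxide may attack C12 and shift the lactone. The fallback sets out from 20 and 13 and returns at 23, and makes no new compound. It is a Nozaki–Hiyama–Kishi coupling (CrCl2, catalytic NiCl2, a chiral 2-(sulfonamidoaryl)oxazoline ligand chosen for the 6R sense, Et3N, THF). This is non-basic, runs under ligand control, gives a weakly nucleophilic chromium alkoxide, and activates the alkenyl iodide far faster than the alkenyl bromide.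

Step 8. Chemoselectivity may be lost by osmylation of the bromoalkene when the vinyl group is consumed slowly, and the β-acyloxy aldehyde may degrade in the aqueous medium. The fallback sets out from 10 and returns at 13 without any oxidant. Conjugate addition of (PhS)2CHLi (THF–DMPU, −78 °C), anti to the C8 side chain, gives the trans dithioacetal lactone F5. Hydrolysis (HgCl2, CaCO3, MeCN–H2O) releases the aldehyde.

Step 20. Acylation of the hindered C6 hydroxyl may be slow, and while it waits, DMAP or carboxylate may add to the methylene lactone, or the lactone may shift from O8 to the free O6. The fallback sets out from 28 and returns at 33, with the methylene masked as its amine adduct. Ketal cleavage of 28 (AcOH–THF–H2O) gives the amino diol F6. Esterification with 32 (DCC, DMAP) gives the amino diester F7. Methylation (MeI) to the quaternary salt F8 and elimination with aqueous NaHCO3 give 33.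

## Further compounds

F1 | step 16 | C2 pinacol boronate of the seco compound (B in place of I in 26) | CC1(C)OB(C[C@@H](O[Si](C(C)C)(C(C)C)C(C)C)/C2=C/[C@@H](OC(C)(C)OC2)[C@@H]2CC(=O)O[C@H]2C/C(C)=C/Br)OC1(C)C
F2 | step 9 | racemic methyl (2Z)-2-[2-{[tert-butyl(dimethyl)silyl]oxy}-1-hydroxyethyl]-3-iodoprop-2-enoate | COC(=O)/C(=C\I)C(O)CO[Si](C)(C)C(C)(C)C
F3 | step 9 | racemic methyl (2Z)-2-[1-acetoxy-2-{[tert-butyl(dimethyl)silyl]oxy}ethyl]-3-iodoprop-2-enoate | COC(=O)/C(=C\I)C(OC(C)=O)CO[Si](C)(C)C(C)(C)C
F4 | step 9 | methyl (2Z)-2-[(1R)-1-acetoxy-2-{[tert-butyl(dimethyl)silyl]oxy}ethyl]-3-iodoprop-2-enoate | COC(=O)/C(=C\I)[C@@H](OC(C)=O)CO[Si](C)(C)C(C)(C)C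
F0 | step 12 | none | none
F5 | step 8 | trans 4-[bis(phenylsulfanyl)methyl]-5-[(2E)-3-bromo-2-methylprop-2-en-1-yl]oxolan-2-one (configuration as in 11) | O=C1C[C@@H](C(Sc2ccccc2)Sc2ccccc2)[C@H](C/C(C)=C/Br)O1
F6 | step 20 | 13-(dimethylamino)-6,15-dihydroxy-3-{[tri(propan-2-yl)silyl]oxy}germacra-1(10),4-dien-12,8-olide (configuration as in 28) | CN(C)CC1C(=O)O[C@H]2C/C(C)=C/C[C@@H](O[Si](C(C)C)(C(C)C)C(C)C)/C(CO)=C/[C@@H](O)[C@H]12
F7 | step 20 | 13-(dimethylamino)-6,15-bis{[(2R)-2-methylbutanoyl]oxy}-3-{[tri(propan-2-yl)silyl]oxy}germacra-1(10),4-dien-12,8-olide | CN(C)CC1C(=O)O[C@H]2C/C(C)=C/C[C@@H](O[Si](C(C)C)(C(C)C)C(C)C)/C(COC(=O)[C@H](C)CC)=C/[C@@H](OC(=O)[C@H](C)CC)[C@H]12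
F8 | step 20 | N-methyl quaternary ammonium iodide of F7 | C[N+](C)(C)CC1C(=O)O[C@H]2C/C(C)=C/C[C@@H](O[Si](C(C)C)(C(C)C)C(C)C)/C(COC(=O)[C@H](C)CC)=C/[C@@H](OC(=O)[C@H](C)CC)[C@H]12.[I-]
A1 | alternative 1 | ten-membered (E,E)-dienyl C10 triflate with C3 methoxymethyl ether, C6 and C15 p-methoxybenzyl ethers, C8 silyl ether and C7 2-(silyloxy)ethyl chain | CC(C)(C)[Si](C)(C)O[C@H]1C/C(OS(=O)(=O)C(F)(F)F)=C/C[C@@H](OCOC)/C(COCc2ccc(OC)cc2)=C/[C@@H](OCc2ccc(OC)cc2)[C@@H]1CCO[Si](C)(C)C(C)(C)C
A2 | alternative 2 | (E)-cyclodec-1(10)-en-4-yn-6-ol with C3 triisopropylsilyl ether, C8 silyl ether and C7 3-(silyloxy)prop-1-en-2-yl group | CC(C)(C)[Si](C)(C)O[C@H]1C/C(C)=C/C[C@@H](O[Si](C(C)C)(C(C)C)C(C)C)C#C[C@@H](O)[C@@H]1C(=C)CO[Si](C)(C)C(C)(C)C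
A3 | alternative 3 | ten-membered (E,E)-diene 12,8-lactone with C3 triethylsilyl ether and C6, C15 p-methoxybenzyl ethers | C1C(=O)O[C@H]2C/C(C)=C/C[C@@H](O[Si](CC)(CC)CC)/C(COCc3ccc(OC)cc3)=C/[C@@H](OCc3ccc(OC)cc3)[C@H]12
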